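## Analysis of the target

Gericudranin E (20) is a dihydroflavonol, a chroman-4-one. Ring A (C4a–C8a) is a phloroglucinol-type benzene with free hydroxyls at C5 and C7, ring C is the pyranone (O1, C2, C3, C4), ring B is a 4-hydroxyphenyl group on C2, and a fourth arene, again 4-hydroxyphenyl, is tied to C6 through a methylene group. There are two adjacent stereocentres, C2 (R) and C3 (R). The aryl group on C2 and the hydroxyl on C3 are trans, both equatorial on the half-chair, which is also the more stable relative arrangement. C3 lies alpha to the C4 ketone and can epimerise through the enol. C2 is benzylic and sits beta to the carbonyl through O1, so base can open ring C by a retro-oxa-Michael reaction to a chalcone and erase it. The alpha-hydroxy ketone is readily dehydrogenated to a flavonol in basic aerobic media, the four phenols are oxidisable, and C2–O1 is a benzylic ether. The hard points are to place the benzyl group at C6 and not at C8, to set the absolute configuration at C2, and to add O3 trans without disturbing C2. The route rests on two features. C4 is a single carbonyl carbon between C4a of ring A and C3, so it can enter as carbon monoxide (11) between an ortho-iodophenol and an arylacetylene. Ring A without ring C has a mirror plane through C6 and C8a (O1 para to the benzylic carbon, O5 and O7 equivalent), so the ring A building block can be a symmetric phenol for which the C6/C8 question does not arise.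

## Retrosynthetic reasoning

**20 from 19.** The four O–benzyl bonds are cut last. Benzyl ethers are chosen because they survive base, organomagnesium reagents, dilute acid, palladium with carbon monoxide 11, homogeneous hydrogenation and the oxidants used. They fall together under neutral hydrogenolysis, which suits the base-sensitive alpha-hydroxy ketone. The C3 hydroxyl is made last and needs no protection.

**19 from 17, and 17 from 15.** The C3–O bond is cut. C3 is alpha to the ketone, so oxygen can be delivered to the enol derivative 17 by a Rubottom oxidation through epoxide 18. The C2 aryl group shields one face, so the oxidant should come anti and give the trans arrangement. The forward sequence must never pass through a free enolate, since that could open ring C and racemise C2, so 17 is made by soft enolisation of 15.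

**15 from 14, through 16.** The C2–H and C3–H bonds are cut, which leads back to the flat, achiral flavone 14. Asymmetric hydrogenation then sets C2 as the only stereocentre. The ruthenium carbene catalyst class suited to flavones also reduces the C4 carbonyl. The route therefore accepts the flavan-4-ol 16 as the hydrogenation product and restores the ketone in a separate oxidation. The C4 configuration of 16 is irrelevant.

**14 from 9, 10 and 11.** Three bonds are cut at once: C4a–C4, C4–C3 and O1–C2. C4 carries nothing but oxygen, so it can be carbon monoxide 11. Ring A then arrives as iodophenol 9 and C2, C3 and ring B as the commercial alkyne 10. This is the most convergent cut available, because it closes ring C and joins all three pieces in one operation. The forward reaction must couple carbonylatively to ynone 12 and then close the six-membered ring through enaminone 13.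

**9 from 8.** The C4a–I bond is cut. Phenol 8 has only two free positions on ring A; they are equivalent and both ortho to the hydroxyl. Whichever is iodinated, the benzyl group ends up para to O1, that is at C6. The regiochemical problem of the target is settled here by symmetry.

**8 from 6, and 6 from 3 and 5 (made from 4).** The bond between the methylene carbon and the outer 4-oxygenated phenyl ring is cut. Cutting instead between C6 and the methylene carbon would mean benzylating a phloroglucinol nucleus, with competing O-alkylation and polyalkylation. With this cut the methylene carbon is already on the ring as the formyl carbon of 3, flanked by the two oxygens that become O5 and O7. Addition of Grignard reagent 5 gives carbinol 6. Ionic hydrogenation removes the carbinol oxygen and, through 7, also frees the phenol.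

**3 from 2, and 2 from 1.** Only protecting-group bonds are cut. In aldehyde 1 the para hydroxyl (later O1) must differ from the two ortho hydroxyls (later O5 and O7). The para hydroxyl is the most acidic and is not hydrogen-bonded to the formyl group, so it takes a temporary methoxymethyl group first (2). The two chelated hydroxyls are then benzylated (3).

## Alternatives that were turned down

**Alternative 1: photochemical benzannulation that builds ring A on a finished ring C.**
- Disconnection: ring A is dismantled instead of ring C. The bonds C8–C8a, C7–C8, C5–C6 and C4a–C5 are cut. This leaves a dihydropyranone that already holds C2 and C3 and carries a diazoacetyl group on C8a (A2), and a siloxyalkyne holding C6, C7 and the benzyl side chain (A3).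
- Forward key step: irradiation of A2 with A3 would trigger a Wolff shift of C8a onto the diazo carbon (C8–C8a). The ketene unit so formed would add across the alkyne (C5–C6 and C7–C8). The four-membered ring would open, and a six-electron closure onto C4a (C4a–C5) with tautomerisation would give phenol A1.
- For: the benzyl group is fixed at C6 by the polarity of the alkyne and not by symmetry. O5 (free) and O7 (silylated) come out differentiated. Both stereocentres are in place before the annulation, so no flavone reduction and no late oxidation are needed.
- Against: A2 is a chiral vinylogous ester with an epimerisable C3 and a C2 that is benzylic and attached to the enol ether oxygen, and it needs its own asymmetric synthesis of several steps. Its enone chromophore can undergo other photoreactions. The final ring closure must engage C4a, the alpha carbon of a cross-conjugated ketone. The propargylic, benzylic methylene of A3 can isomerise to an allene. Both partners are multistep, so the sequence would be clearly longer than eleven steps.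
- Comparison: on regiocontrol and on differentiation of the ring A oxygens this plan is the stronger one. The chosen route offers instead commercial or few-step fragments, achiral intermediates up to 14, and stereocentres introduced only on robust late compounds.

**Alternative 2: ether formation from a glycidic amide, then anionic ring closure at C4–C4a.**
- Disconnection: C4–C4a and O1–C2 are cut. Phenol 8 would open the trans glycidic Weinreb amide A6 at its benzylic carbon (O1–C2). After silylation of O3 and bromination at C4a this gives bromide A5.
- Forward key step: bromine–lithium exchange on A5 with an alkyllithium at low temperature, then attack of the C4a carbanion centre on the amide carbonyl, closes ring C as ketone A4.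
- For: it shares phenol 8 with the chosen route. Both stereocentres come from one well-established asymmetric epoxidation, and the trans relationship follows from inversion on opening. No redox adjustment follows ring closure and no pressure equipment is needed. The step count is similar or slightly lower.
- Against: the ether formation joins an ambident, very electron-rich phenol to a 4-alkoxybenzylic epoxide carbon. Ionisation there would erode the configuration at C2, and C-alkylation of ring A ortho to the hydroxyl competes. In the ring closure the carbanion centre sits in a molecule with doubly benzylic methylene protons and with a C3–H that is alpha to the amide and beta to an aryloxy leaving group. Proton transfer and beta-elimination back to the phenoxide therefore compete with the acyl transfer.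
- Comparison: this plan is stronger in how the stereocentres are set and equal in length. The chosen route offers instead bond formations that never pass through an ionisable C2 or a carbanion next to acidic C–H bonds, and a key step of a well-documented type on a substrate without stereocentres.

**Alternative 3: ortho-quinone methide cycloaddition that builds ring C.**
- Disconnection: C3–C4 and O1–C2 are cut in a formal [4+2] sense, giving salicylaldehyde A8 (one formylation away from phenol 8) and enol acetate A9.
- Forward key step: an orthoformate and a confined chiral Brønsted acid would turn the formyl group of A8 into an O-methyl oxocarbenium centre of ortho-quinone methide type at C4. C3 of A9 would attack it and the phenol oxygen would close on C2, giving chroman A7.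
- For: it is the most convergent plan. Ring C and both stereocentres would arise in one catalytic enantioselective step from two simple pieces, and it is the shortest sequence on paper.
- Against: the donor oxygens at C5 and C7 stabilise the cationic centre and lower its electrophilicity. The C5 benzyloxy group is peri to the reacting carbon and must fit, with three further benzyl groups, into a confined catalyst pocket. The alkene of A9 is polarised in opposite senses by its aryl and acetoxy substituents, so regiochemistry is contested. A stepwise cationic addition allows bond rotation before ring closure, which would erode the trans selectivity. A7 is at the wrong oxidation level at C4, so the methyl ether has to be hydrolysed through a highly stabilised C4 cation and oxidised, and the acetate removed without epimerising C3. The key reaction has no counterpart on so heavily substituted an aldehyde.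
- Comparison: this plan is stronger on convergence and on forming both stereocentres at once. The chosen route offers instead reaction types that are known for flavonoid substrates at every stage, and the correct oxidation level at C4 from the moment carbon monoxide 11 is inserted.

Key step: step 6

Assumption: the (R,R) antipode of the carbene precursor SINpEt·HBF4, 1,3-bis[(R)-1-(naphthalen-1-yl)ethyl]-4,5-dihydroimidazolium tetrafluoroborate, is taken to deliver hydrogen to the face of C2 that gives the 2S configuration. Should the sense be the opposite, the (S,S) antipode is used and nothing else changes.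

## Route

Step 1
Reactants: 1 2,4,6-trihydroxybenzaldehyde
Product: 2 2,6-dihydroxy-4-(methoxymethoxy)benzaldehyde
Conditions: MOMCl (1.0 equiv), i-Pr2NEt (1.1 equiv), THF, −20 → 0 °C
Reagents that add atoms: chloromethyl methyl ether, COCCl
Why: Williamson-type O-alkylation; the C4 hydroxyl, para to the formyl group, is the most acidic and is not held in a hydrogen bond, whereas the ortho hydroxyls are chelated to the carbonyl oxygen, so one equivalent of a reactive halide at low temperature should alkylate O4 first, and over-alkylated material is separable.

Step 2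
Reactants: 2 2,6-dihydroxy-4-(methoxymethoxy)benzaldehyde
Product: 3 2,6-bis(benzyloxy)-4-(methoxymethoxy)benzaldehyde
Conditions: BnBr (2.5 equiv), K2CO3 (3 equiv), DMF, 60 °C
Reagents that add atoms: benzyl bromide, BrCc1ccccc1
Why: Williamson ether synthesis under the forcing conditions (polar aprotic solvent, heat) that chelated ortho-hydroxybenzaldehydes need; the acetal is stable to base and the electron-withdrawing formyl group disfavours C-alkylation of the ring.

Step 3
Reactants: 3 2,6-bis(benzyloxy)-4-(methoxymethoxy)benzaldehyde; 4 1-(benzyloxy)-4-bromobenzene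
Product: 6 [2,6-bis(benzyloxy)-4-(methoxymethoxy)phenyl][4-(benzyloxy)phenyl]methanol (racemic), via 4-(benzyloxy)phenylmagnesium bromide 5 (not isolated)
Conditions: 4, Mg, THF, reflux; then 3, THF, 0 °C → rt; aq. NH4Cl
Reagents that add atoms: none
Why: Grignard addition to an aldehyde; magnesium inserts into the C–Br bond without touching the benzyl ether, the ortho benzyloxy groups of 3 can chelate magnesium and do not block the formyl carbon, and the new carbinol centre is racemic and is removed in step 4.

Step 4
Reactants: 6 [2,6-bis(benzyloxy)-4-(methoxymethoxy)phenyl][4-(benzyloxy)phenyl]methanol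
Product: 8 3,5-bis(benzyloxy)-4-[4-(benzyloxy)benzyl]phenol, via 1,3-bis(benzyloxy)-2-[4-(benzyloxy)benzyl]-5-(methoxymethoxy)benzene 7 (not isolated)
Conditions: Et3SiH (5 equiv), CF3CO2H, CH2Cl2, −20 °C → rt
Reagents that add atoms: none
Why: Ionic hydrogenation: the doubly benzylic alcohol ionises in acid to a benzhydryl cation stabilised by three alkoxy groups on one ring and one on the other, and the silane transfers hydride to give 7; the same acid then cleaves the aryl methoxymethyl acetal, whose methoxymethyl cation is also reduced by the silane and so cannot alkylate the electron-rich ring, while aryl benzyl ethers are stable to dilute CF3CO2H at room temperature.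

Step 5
Reactants: 8 3,5-bis(benzyloxy)-4-[4-(benzyloxy)benzyl]phenol
Product: 9 3,5-bis(benzyloxy)-4-[4-(benzyloxy)benzyl]-2-iodophenol
Conditions: NIS (1.0 equiv), CH2Cl2, −40 → 0 °C, dark
Reagents that add atoms: N-iodosuccinimide, O=C1CCC(=O)N1I
Why: Electrophilic aromatic iodination; the phloroglucinol-type ring is by far the most nucleophilic arene, its position para to the hydroxyl is blocked by the benzyl group and the two free ortho positions are equivalent, so one equivalent of reagent at low temperature should give a single mono-iodide.

Step 6
Reactants: 9 3,5-bis(benzyloxy)-4-[4-(benzyloxy)benzyl]-2-iodophenol; 10 1-(benzyloxy)-4-ethynylbenzene; 11 carbon monoxide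
Product: 14 5,7-bis(benzyloxy)-6-[4-(benzyloxy)benzyl]-2-[4-(benzyloxy)phenyl]-4H-chromen-4-one, via ortho-hydroxyaryl ynone 12 (not isolated), via diethylamino enone 13 (not isolated)
Conditions: PdCl2(PPh3)2 (5 mol %), CO (20 bar), Et2NH, 120 °C, autoclave
Reagents that add atoms: none
Why: PdCl2(PPh3)2 is reduced in the flask to zerovalent palladium, which inserts into the C4a–I bond of 9; carbon monoxide 11 then inserts to give an aroyl–palladium species, and the acetylide formed from 10 and the amine couples with it (C4a–C4 and C4–C3) to give ynone 12. Diethylamine adds to the ynone in conjugate fashion to give the beta-amino enone 13, and the phenol oxygen then attacks C2 and expels the amine, a 6-endo-trig addition–elimination that closes ring C (O1–C2) as the 4-pyranone of 14. The closest known reaction type is the palladium-catalysed carbonylative Sonogashira coupling and cyclisation of 2-iodophenols with terminal alkynes to flavones. No stereocentre is formed. The step needs ring-size selectivity (flavone rather than the aurone from 5-exo attack at C3) and chemoselectivity for carbonylative coupling over direct alkynylation, which would end in a 2-arylbenzofuran, and over capture of the aroyl complex by the amine. The ring size is secured by the amine, because in 13 only C2 carries a leaving group; the chemoselectivity is secured by the carbon monoxide pressure and the absence of copper. The position of the benzyl group needs no control, since 9 has a single C–I bond that derives from two equivalent positions of 8. The two ortho substituents slow oxidative addition, which the reactive C–I bond and the temperature should offset, and benzyl ethers are inert to these conditions.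

Step 7
Reactants: 14 5,7-bis(benzyloxy)-6-[4-(benzyloxy)benzyl]-2-[4-(benzyloxy)phenyl]-4H-chromen-4-one
Product: 16 (2S)-5,7-bis(benzyloxy)-6-[4-(benzyloxy)benzyl]-2-[4-(benzyloxy)phenyl]chroman-4-ol (C4 epimers; mainly 2,4-cis), via (2S)-flavanone 15 (not isolated)
Conditions: Ru(cod)(2-methylallyl)2 (5 mol %), (R,R)-SINpEt·HBF4 (10 mol %), KOt-Bu (15 mol %), toluene/n-hexane, H2 (100 bar), 40 °C
Reagents that add atoms: none
Why: Homogeneous asymmetric hydrogenation of a flavone with a ruthenium N-heterocyclic carbene catalyst; hydrogen adds across C2=C3 from the face selected by the C2-symmetric carbene, which sets C2 as S, and this catalyst class goes on to reduce the C4 carbonyl, so the flavan-4-ol is taken as the product, with its C4 configuration of no consequence; a homogeneous ruthenium catalyst should not hydrogenolyse benzyl ethers, and the acid-sensitive product is used crude.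

Step 8
Reactants: 16 (2S)-5,7-bis(benzyloxy)-6-[4-(benzyloxy)benzyl]-2-[4-(benzyloxy)phenyl]chroman-4-ol
Product: 15 (2S)-5,7-bis(benzyloxy)-6-[4-(benzyloxy)benzyl]-2-[4-(benzyloxy)phenyl]chroman-4-one
Conditions: Dess–Martin periodinane, NaHCO3, CH2Cl2, 0 °C → rt
Reagents that add atoms: none
Why: Dess–Martin oxidation of a secondary benzylic alcohol under buffered, non-basic conditions restores the C4 ketone without ionising C4 or opening ring C, so the C2 configuration is kept and both C4 epimers converge on one ketone.

Step 9
Reactants: 15 (2S)-5,7-bis(benzyloxy)-6-[4-(benzyloxy)benzyl]-2-[4-(benzyloxy)phenyl]chroman-4-one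
Product: 17 (2S)-5,7-bis(benzyloxy)-6-[4-(benzyloxy)benzyl]-2-[4-(benzyloxy)phenyl]-4-(trimethylsilyloxy)-2H-chromene
Conditions: TMSOTf, Et3N, CH2Cl2, 0 °C
Reagents that add atoms: trimethylsilyl trifluoromethanesulfonate, C[Si](C)(C)OS(=O)(=O)C(F)(F)F
Why: Soft enolisation: O-silylation of the ketone and removal of a C3 proton by the amine give the only possible silyl enol ether without a free enolate, which avoids the retro-oxa-Michael opening that would racemise C2; the product is used crude.

Step 10
Reactants: 17 (2S)-5,7-bis(benzyloxy)-6-[4-(benzyloxy)benzyl]-2-[4-(benzyloxy)phenyl]-4-(trimethylsilyloxy)-2H-chromene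
Product: 19 (2R,3R)-5,7-bis(benzyloxy)-6-[4-(benzyloxy)benzyl]-2-[4-(benzyloxy)phenyl]-3-hydroxychroman-4-one, via silyloxy epoxide 18 (not isolated)
Conditions: DMDO, acetone/CH2Cl2, −40 → 0 °C; then 1 M HCl, THF, 0 °C
Reagents that add atoms: dimethyldioxirane, CC1(C)OO1
Why: Rubottom oxidation: the dioxirane epoxidises the electron-rich C3=C4 enol ether bond from the face opposite to the aryl group on the neighbouring C2, and mild acid opens the silyloxy epoxide and removes the silyl group to give the alpha-hydroxy ketone with O3 trans to the aryl group (3R); the trans isomer is also the thermodynamically preferred one, and neutral to weakly acidic conditions leave C2 untouched.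

Step 11
Reactants: 19 (2R,3R)-5,7-bis(benzyloxy)-6-[4-(benzyloxy)benzyl]-2-[4-(benzyloxy)phenyl]-3-hydroxychroman-4-one
Product: 20 gericudranin E
Conditions: H2 (1 atm), Pd/C (10 %), EtOAc/MeOH, rt
Reagents that add atoms: none
Why: Catalytic hydrogenolysis of the four aryl benzyl ethers under neutral conditions at atmospheric pressure; the aryl ketone, the secondary alcohol and the diarylmethane should not be reduced, and the reaction is stopped at full debenzylation to spare the benzylic C2–O1 bond.

## Compound list

1 | 2,4,6-trihydroxybenzaldehyde | O=Cc1c(O)cc(O)cc1O | starting material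
2 | 2,6-dihydroxy-4-(methoxymethoxy)benzaldehyde | COCOc1cc(O)c(C=O)c(O)c1 | intermediate
3 | 2,6-bis(benzyloxy)-4-(methoxymethoxy)benzaldehyde | COCOc1cc(OCc2ccccc2)c(C=O)c(OCc2ccccc2)c1 | intermediate
4 | 1-(benzyloxy)-4-bromobenzene | Brc1ccc(OCc2ccccc2)cc1 | starting material
5 | 4-(benzyloxy)phenylmagnesium bromide (not isolated) | Br[Mg]c1ccc(OCc2ccccc2)cc1 | intermediate
6 | [2,6-bis(benzyloxy)-4-(methoxymethoxy)phenyl][4-(benzyloxy)phenyl]methanol, racemic | COCOc1cc(OCc2ccccc2)c(C(O)c2ccc(OCc3ccccc3)cc2)c(OCc2ccccc2)c1 | intermediate
7 | 1,3-bis(benzyloxy)-2-[4-(benzyloxy)benzyl]-5-(methoxymethoxy)benzene (not isolated) | COCOc1cc(OCc2ccccc2)c(Cc2ccc(OCc3ccccc3)cc2)c(OCc2ccccc2)c1 | intermediate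
8 | 3,5-bis(benzyloxy)-4-[4-(benzyloxy)benzyl]phenol | Oc1cc(OCc2ccccc2)c(Cc2ccc(OCc3ccccc3)cc2)c(OCc2ccccc2)c1 | intermediate
9 | 3,5-bis(benzyloxy)-4-[4-(benzyloxy)benzyl]-2-iodophenol | Oc1cc(OCc2ccccc2)c(Cc2ccc(OCc3ccccc3)cc2)c(OCc2ccccc2)c1I | intermediate
10 | 1-(benzyloxy)-4-ethynylbenzene | C#Cc1ccc(OCc2ccccc2)cc1 | starting material
11 | carbon monoxide | [C-]#[O+] | starting material
12 | 1-{2,4-bis(benzyloxy)-3-[4-(benzyloxy)benzyl]-6-hydroxyphenyl}-3-[4-(benzyloxy)phenyl]prop-2-yn-1-one (not isolated) | O=C(C#Cc1ccc(OCc2ccccc2)cc1)c1c(O)cc(OCc2ccccc2)c(Cc2ccc(OCc3ccccc3)cc2)c1OCc1ccccc1 | intermediate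
13 | 1-{2,4-bis(benzyloxy)-3-[4-(benzyloxy)benzyl]-6-hydroxyphenyl}-3-[4-(benzyloxy)phenyl]-3-(diethylamino)prop-2-en-1-one, alkene geometry not defined (not isolated) | CCN(CC)C(=CC(=O)c1c(O)cc(OCc2ccccc2)c(Cc2ccc(OCc3ccccc3)cc2)c1OCc1ccccc1)c1ccc(OCc2ccccc2)cc1 | intermediate
14 | 5,7-bis(benzyloxy)-6-[4-(benzyloxy)benzyl]-2-[4-(benzyloxy)phenyl]-4H-chromen-4-one | O=c1cc(-c2ccc(OCc3ccccc3)cc2)oc2cc(OCc3ccccc3)c(Cc3ccc(OCc4ccccc4)cc3)c(OCc3ccccc3)c12 | intermediate
15 | (2S)-5,7-bis(benzyloxy)-6-[4-(benzyloxy)benzyl]-2-[4-(benzyloxy)phenyl]chroman-4-one (passed through in step 7, isolated in step 8) | O=C1c2c(cc(OCc3ccccc3)c(Cc3ccc(OCc4ccccc4)cc3)c2OCc2ccccc2)O[C@H](c2ccc(OCc3ccccc3)cc2)C1 | intermediate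
16 | (2S)-5,7-bis(benzyloxy)-6-[4-(benzyloxy)benzyl]-2-[4-(benzyloxy)phenyl]chroman-4-ol, C4 epimers, mainly 2,4-cis | OC1c2c(cc(OCc3ccccc3)c(Cc3ccc(OCc4ccccc4)cc3)c2OCc2ccccc2)O[C@H](c2ccc(OCc3ccccc3)cc2)C1 | intermediate
17 | (2S)-5,7-bis(benzyloxy)-6-[4-(benzyloxy)benzyl]-2-[4-(benzyloxy)phenyl]-4-(trimethylsilyloxy)-2H-chromene | C[Si](C)(C)OC1=C[C@@H](c2ccc(OCc3ccccc3)cc2)Oc2cc(OCc3ccccc3)c(Cc3ccc(OCc4ccccc4)cc3)c(OCc3ccccc3)c12 | intermediate
18 | 3,4-epoxide of 17: 5,7-bis(benzyloxy)-6-[4-(benzyloxy)benzyl]-2-[4-(benzyloxy)phenyl]-3,4-epoxy-4-(trimethylsilyloxy)chroman, oxirane oxygen on the face opposite to the C2 aryl group, C2 as in 17 (not isolated) | C[Si](C)(C)O[C@]12c3c(cc(OCc4ccccc4)c(Cc4ccc(OCc5ccccc5)cc4)c3OCc3ccccc3)O[C@H](c3ccc(OCc4ccccc4)cc3)[C@H]1O2 | intermediate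
19 | (2R,3R)-5,7-bis(benzyloxy)-6-[4-(benzyloxy)benzyl]-2-[4-(benzyloxy)phenyl]-3-hydroxychroman-4-one | O=C1c2c(cc(OCc3ccccc3)c(Cc3ccc(OCc4ccccc4)cc3)c2OCc2ccccc2)O[C@H](c2ccc(OCc3ccccc3)cc2)[C@H]1O | intermediate
20 | gericudranin E, (2R,3R)-3,5,7-trihydroxy-6-(4-hydroxybenzyl)-2-(4-hydroxyphenyl)chroman-4-one | O=C1c2c(cc(O)c(Cc3ccc(O)cc3)c2O)O[C@H](c2ccc(O)cc2)[C@H]1O | target

## Step count and least certain steps

Total step count: 11. Longest linear sequence: 11 steps, from 1 to 20. Grignard reagent 5 is made from 4 and used within step 3, and 10 and 11 enter at step 6.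

**Step 6 (key step).**
- What may go wrong: oxidative addition at the doubly ortho-substituted, electron-rich C–I bond may be slow, so that protodeiodination takes over. The aroyl–palladium intermediate may be captured by the amine instead of the alkyne. Direct alkynylation without uptake of carbon monoxide, followed by closure to a benzofuran, is a further drain.
- Fallback: it sets out from 9 and returns at 14, and it brings C4 in as an acetyl carbon instead of carbon monoxide. Stille coupling of 9 with tributyl(1-ethoxyvinyl)stannane (Pd(PPh3)4, toluene, 100 °C) would give 3,5-bis(benzyloxy)-4-[4-(benzyloxy)benzyl]-2-(1-ethoxyvinyl)phenol F1. Dilute HCl hydrolyses it without isolation to 1-{2,4-bis(benzyloxy)-3-[4-(benzyloxy)benzyl]-6-hydroxyphenyl}ethanone F2. Claisen–Schmidt condensation of F2 with 4-(benzyloxy)benzaldehyde (KOH, EtOH/THF) would give (E)-1-{2,4-bis(benzyloxy)-3-[4-(benzyloxy)benzyl]-6-hydroxyphenyl}-3-[4-(benzyloxy)phenyl]prop-2-en-1-one F3. Oxidative cyclisation of F3 with catalytic iodine in DMSO at 120 °C closes ring C to flavone 14.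

**Step 7.**
- What may go wrong: facial discrimination at C2 may be poor, because the large C5 benzyloxy group and the four benzyl ethers change how the flavone sits in the chiral pocket. Turnover may be low for this crowded, poorly soluble substrate. Partial saturation of benzyl ether arenes at high pressure is possible.
- Fallback: it sets out from 14 and returns at 15, passing over 16 and step 8. Conjugate hydride addition with LiBH(s-Bu)3 (THF, −78 °C) would give racemic 5,7-bis(benzyloxy)-6-[4-(benzyloxy)benzyl]-2-[4-(benzyloxy)phenyl]chroman-4-one F4. Kinetic resolution by asymmetric transfer hydrogenation (Cp*RhCl[(R,R)-TsDPEN] or its mirror image, HCO2H/Et3N) would then reduce the 2R enantiomer to (2R,4R)-5,7-bis(benzyloxy)-6-[4-(benzyloxy)benzyl]-2-[4-(benzyloxy)phenyl]chroman-4-ol F5 and leave the (2S)-flavanone 15, at the cost of half the material.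

**Step 10.**
- What may go wrong: the oxidant may attack the face syn to the aryl group if the aryl group on the half-chair shields little. The dioxirane may oxidise the electron-rich ring A or the benzylic positions. The alpha-hydroxy ketone may be dehydrogenated to the flavonol during work-up.
- Fallback: it sets out from 15 and returns at 19, passing over 17 and 18. Oxygen is transferred directly to a metal enolate instead of through an enol ether epoxide. Deprotonation with KN(SiMe3)2 (THF, −78 °C) gives the potassium enolate of 15 F6. It is oxidised at that temperature with 3-phenyl-2-(phenylsulfonyl)oxaziridine, anti to the aryl group, and quenched cold with aq. NH4Cl to limit ring opening.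

**Step 11.**
- What may go wrong: hydrogenolysis of the benzylic C2–O1 bond (ring opening) or reduction of the C4 ketone may compete with removal of the four benzyl groups, of which the hindered C5 ether is the slowest.
- Fallback: it sets out from 19 and returns at 20 and makes no new compound (F0). The benzyl groups are removed by Lewis acid dealkylation with BCl3 and pentamethylbenzene as cation scavenger (CH2Cl2, −78 °C), which cannot reduce the ring.

**Step 1.**
- What may go wrong: alkylation may occur at a second hydroxyl or at O2 instead of O4, because selectivity rests only on the difference in acidity and hydrogen bonding.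
- Fallback: it sets out from 1 and returns at 8. It uses a bulky silyl group, so that size adds to the electronic preference. TBDPSCl and imidazole (DMF, 0 °C) would give 4-(tert-butyldiphenylsilyloxy)-2,6-dihydroxybenzaldehyde F7. Mitsunobu benzylation (BnOH, PPh3, DIAD, THF), which avoids the carbonate base that could cleave the aryl silyl ether, would give 2,6-bis(benzyloxy)-4-(tert-butyldiphenylsilyloxy)benzaldehyde F8. Addition of Grignard reagent 5 gives [2,6-bis(benzyloxy)-4-(tert-butyldiphenylsilyloxy)phenyl][4-(benzyloxy)phenyl]methanol F9. Et3SiH/CF3CO2H gives {3,5-bis(benzyloxy)-4-[4-(benzyloxy)benzyl]phenoxy}(tert-butyl)diphenylsilane F10, and Bu4NF (THF, 0 °C) frees phenol 8.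

## Further compounds

F1 | step 6 | 3,5-bis(benzyloxy)-4-[4-(benzyloxy)benzyl]-2-(1-ethoxyvinyl)phenol | CCOC(=C)c1c(O)cc(OCc2ccccc2)c(Cc2ccc(OCc3ccccc3)cc2)c1OCc1ccccc1
F2 | step 6 | 1-{2,4-bis(benzyloxy)-3-[4-(benzyloxy)benzyl]-6-hydroxyphenyl}ethanone | CC(=O)c1c(O)cc(OCc2ccccc2)c(Cc2ccc(OCc3ccccc3)cc2)c1OCc1ccccc1
F3 | step 6 | (E)-1-{2,4-bis(benzyloxy)-3-[4-(benzyloxy)benzyl]-6-hydroxyphenyl}-3-[4-(benzyloxy)phenyl]prop-2-en-1-one | O=C(/C=C/c1ccc(OCc2ccccc2)cc1)c1c(O)cc(OCc2ccccc2)c(Cc2ccc(OCc3ccccc3)cc2)c1OCc1ccccc1
F4 | step 7 | racemic 5,7-bis(benzyloxy)-6-[4-(benzyloxy)benzyl]-2-[4-(benzyloxy)phenyl]chroman-4-one | O=C1CC(c2ccc(OCc3ccccc3)cc2)Oc2cc(OCc3ccccc3)c(Cc3ccc(OCc4ccccc4)cc3)c(OCc3ccccc3)c12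
F5 | step 7 | (2R,4R)-5,7-bis(benzyloxy)-6-[4-(benzyloxy)benzyl]-2-[4-(benzyloxy)phenyl]chroman-4-ol | O[C@H]1c2c(cc(OCc3ccccc3)c(Cc3ccc(OCc4ccccc4)cc3)c2OCc2ccccc2)O[C@@H](c2ccc(OCc3ccccc3)cc2)C1
F6 | step 10 | potassium enolate of 15, potassium (2S)-5,7-bis(benzyloxy)-6-[4-(benzyloxy)benzyl]-2-[4-(benzyloxy)phenyl]-2H-chromen-4-olate | [K+].[O-]C1=C[C@@H](c2ccc(OCc3ccccc3)cc2)Oc2cc(OCc3ccccc3)c(Cc3ccc(OCc4ccccc4)cc3)c(OCc3ccccc3)c12
F0 | step 11 | none | none
F7 | step 1 | 4-(tert-butyldiphenylsilyloxy)-2,6-dihydroxybenzaldehyde | O=Cc1c(O)cc(O[Si](c2ccccc2)(c2ccccc2)C(C)(C)C)cc1O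
F8 | step 1 | 2,6-bis(benzyloxy)-4-(tert-butyldiphenylsilyloxy)benzaldehyde | O=Cc1c(OCc2ccccc2)cc(O[Si](c2ccccc2)(c2ccccc2)C(C)(C)C)cc1OCc1ccccc1
F9 | step 1 | [2,6-bis(benzyloxy)-4-(tert-butyldiphenylsilyloxy)phenyl][4-(benzyloxy)phenyl]methanol, racemic | OC(c1ccc(OCc2ccccc2)cc1)c1c(OCc2ccccc2)cc(O[Si](c2ccccc2)(c2ccccc2)C(C)(C)C)cc1OCc1ccccc1
F10 | step 1 | {3,5-bis(benzyloxy)-4-[4-(benzyloxy)benzyl]phenoxy}(tert-butyl)diphenylsilane | CC(C)(C)[Si](Oc1cc(OCc2ccccc2)c(Cc2ccc(OCc3ccccc3)cc2)c(OCc2ccccc2)c1)(c1ccccc1)c1ccccc1
A1 | alternative 1 | (2R,3R)-3-(benzyloxy)-6-[4-(benzyloxy)benzyl]-2-[4-(benzyloxy)phenyl]-5-hydroxy-7-(triisopropylsilyloxy)chroman-4-one | O=C1c2c(cc(O[Si](C(C)C)(C(C)C)C(C)C)c(Cc3ccc(OCc4ccccc4)cc3)c2O)O[C@H](c2ccc(OCc3ccccc3)cc2)[C@H]1OCc1ccccc1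
A2 | alternative 1 | 2,3-trans-3-(benzyloxy)-2-[4-(benzyloxy)phenyl]-6-(diazoacetyl)-2,3-dihydro-4H-pyran-4-one, configured at C2 and C3 as in the target | O=C1C=C(C(=O)C=[N+]=[N-])O[C@H](c2ccc(OCc3ccccc3)cc2)[C@H]1OCc1ccccc1
A3 | alternative 1 | {3-[4-(benzyloxy)phenyl]prop-1-yn-1-yloxy}triisopropylsilane | CC(C)[Si](OC#CCc1ccc(OCc2ccccc2)cc1)(C(C)C)C(C)C
A4 | alternative 2 | (2R,3R)-5,7-bis(benzyloxy)-6-[4-(benzyloxy)benzyl]-2-[4-(benzyloxy)phenyl]-3-(tert-butyldimethylsilyloxy)chroman-4-one | O=C1c2c(cc(OCc3ccccc3)c(Cc3ccc(OCc4ccccc4)cc3)c2OCc2ccccc2)O[C@H](c2ccc(OCc3ccccc3)cc2)[C@H]1O[Si](C)(C)C(C)(C)C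
A5 | alternative 2 | 3-{2-bromo-3,5-bis(benzyloxy)-4-[4-(benzyloxy)benzyl]phenoxy}-3-[4-(benzyloxy)phenyl]-2-(tert-butyldimethylsilyloxy)-N-methoxy-N-methylpropanamide, configured at both carbons as in the target | Brc1c(OCc2ccccc2)c(Cc2ccc(OCc3ccccc3)cc2)c(OCc2ccccc2)cc1O[C@H](c1ccc(OCc2ccccc2)cc1)[C@H](C(=O)N(C)OC)O[Si](C)(C)C(C)(C)C
A6 | alternative 2 | trans-3-[4-(benzyloxy)phenyl]-N-methoxy-N-methyloxirane-2-carboxamide, the enantiomer that gives A5 on opening with inversion at the benzylic carbon | CON(C)C(=O)[C@@H]1O[C@H]1c1ccc(OCc2ccccc2)cc1
A7 | alternative 3 | 2,3-trans-(2R)-3-acetoxy-5,7-bis(benzyloxy)-6-[4-(benzyloxy)benzyl]-2-[4-(benzyloxy)phenyl]-4-methoxychroman, C4 epimers | COC1c2c(cc(OCc3ccccc3)c(Cc3ccc(OCc4ccccc4)cc3)c2OCc2ccccc2)O[C@H](c2ccc(OCc3ccccc3)cc2)[C@H]1OC(C)=O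
A8 | alternative 3 | 4,6-bis(benzyloxy)-5-[4-(benzyloxy)benzyl]-2-hydroxybenzaldehyde | O=Cc1c(O)cc(OCc2ccccc2)c(Cc2ccc(OCc3ccccc3)cc2)c1OCc1ccccc1
A9 | alternative 3 | (E)-2-[4-(benzyloxy)phenyl]ethenyl acetate | CC(=O)O/C=C/c1ccc(OCc2ccccc2)cc1
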